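**Strategy.** Everything rests on closing the 1,2-dioxane ring last, at its most congested bond O1–C6. The precursor is an open-chain (3S)-hydroperoxide that is homoallylic to a (5E)-trisubstituted C5=C6 alkene. Divalent mercury activates the alkene and the hydroperoxide oxygen adds to C6 in a 6-endo, Markovnikov, anti fashion; borohydride then turns C5–Hg into the ring CH2. The step exploits that C6 is fully substituted and flanked by the C5 methylene, and that the C4 ethyl centre is allylic: alkene geometry plus a chair with the C4 ethyl equatorial fix C6. The precursor is assembled convergently by Marshall propargylation, anti SN2′ allylation and Negishi coupling at C6–C7.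

Key step: step 15

Remark on numbering: the carbon chain of the target is numbered C1 (carboxyl carbon) to C14; the ring is O1–O2–C3–C4–C5–C6, with O1 on C6 and O2 on C3.
Assumption: 3-[(tert-butyldimethylsilyl)oxy]propanal (7) and (2R)-3-bromo-2-methylpropan-1-ol (16) are taken as purchasable.

Step 1
Reactants: 1 but-1-yne; 2 N-methoxy-N-methylpropanamide
Product: 4 hept-4-yn-3-one, via lithium but-1-ynide 3 (not isolated)
Conditions: n-BuLi, THF, −78 °C; then 2, −78 → 0 °C; aq. NH4Cl
Reagents that add atoms: none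
Why: Weinreb ketone synthesis: the lithium acetylide adds once to the N-methoxy-N-methylamide and the chelated tetrahedral adduct releases the ynone only on work-up.

Step 2
Reactants: 4 hept-4-yn-3-one
Product: 5 (3R)-hept-4-yn-3-ol
Conditions: Ru[(R,R)-TsDPEN](p-cymene) (1 mol %), propan-2-ol, 25 °C
Reagents that add atoms: none
Why: Noyori asymmetric transfer hydrogenation of an alkynyl ketone, in which the alkynyl group takes the place of the aryl group in the hydride-transfer transition state, so the (R,R) catalyst should give the 3R carbinol.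

Step 3
Reactants: 5 (3R)-hept-4-yn-3-ol
Product: 6 (3R)-hept-4-yn-3-yl methanesulfonate
Conditions: MsCl, Et3N, CH2Cl2, −20 °C
Reagents that add atoms: methanesulfonyl chloride, CS(=O)(=O)Cl
Why: Mesylation at oxygen, which leaves the carbinol configuration untouched.

Step 4
Reactants: 6 (3R)-hept-4-yn-3-yl methanesulfonate; 7 3-[(tert-butyldimethylsilyl)oxy]propanal
Product: 9 (3R,4S)-1-[(tert-butyldimethylsilyl)oxy]-4-ethyloct-5-yn-3-ol, via allenylzinc 8 (not isolated)
Conditions: Pd(OAc)2 (5 mol %), PPh3 (5 mol %), Et2Zn (3 equiv), THF, −78 → −20 °C; aq. NH4Cl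
Reagents that add atoms: none
Why: Marshall propargylation: zerovalent palladium formed in the flask adds to the mesylate in an anti SN2′ sense, transmetallation to zinc with retention gives the chiral allenylzinc, and its cyclic syn SE2′ addition to the aldehyde transfers the mesylate chirality to C4 (4S) while the chair-like transition state with the aldehyde substituent away from the ethyl group sets the anti carbinol at C3 (3R).

Step 5
Reactants: 9 (3R,4S)-1-[(tert-butyldimethylsilyl)oxy]-4-ethyloct-5-yn-3-ol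
Product: 11 (3R,4S,5E)-1-[(tert-butyldimethylsilyl)oxy]-4-ethyl-6-iodooct-5-en-3-ol, via alkenylzirconocene 10 (not isolated)
Conditions: Cp2Zr(H)Cl (3 equiv), THF, 25 → 45 °C; then I2, THF, 0 °C
Reagents that add atoms: iodine, II
Why: Hydrozirconation–iodination: syn addition of Zr–H places zirconium on the less hindered alkyne carbon C6 (ethyl side, reinforced by equilibration with excess reagent), and iodinolysis with retention should give the E iodide with the C6 ethyl cis to C4.

Step 6
Reactants: 4 hept-4-yn-3-one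
Product: 12 (3S)-hept-4-yn-3-ol
Conditions: Ru[(S,S)-TsDPEN](p-cymene) (1 mol %), propan-2-ol, 25 °C
Reagents that add atoms: none
Why: The same Noyori asymmetric transfer hydrogenation with the mirror-image catalyst should give the 3S carbinol from the common ynone.

Step 7
Reactants: 12 (3S)-hept-4-yn-3-ol
Product: 13 (3S,4E)-hept-4-en-3-ol
Conditions: NaAlH2(OCH2CH2OMe)2, THF, 0 → 25 °C; aq. Rochelle salt
Reagents that add atoms: none
Why: Alkoxide-directed trans-hydroalumination of the propargylic alcohol followed by protonolysis gives the E allylic alcohol without touching the carbinol centre.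

Step 8
Reactants: 13 (3S,4E)-hept-4-en-3-ol; 14 pyridine-2-carboxylic acid
Product: 15 (3S,4E)-hept-4-en-3-yl pyridine-2-carboxylate
Conditions: DCC, DMAP (cat.), CH2Cl2, 0 → 25 °C
Reagents that add atoms: none
Why: Steglich esterification installs the chelating picolinate leaving group needed for the copper-mediated allylic substitution.

Step 9
Reactants: 16 (2R)-3-bromo-2-methylpropan-1-ol
Product: 17 [(2R)-3-bromo-2-methylpropoxy](tert-butyl)dimethylsilane
Conditions: TBSCl, imidazole, DMF, 25 °C
Reagents that add atoms: tert-butyldimethylsilyl chloride, CC(C)(C)[Si](C)(C)Cl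
Why: Silylation of the primary alcohol of a chiral-pool building block that already carries the future C8 methyl stereocentre.

Step 10
Reactants: 17 [(2R)-3-bromo-2-methylpropoxy](tert-butyl)dimethylsilane; 15 (3S,4E)-hept-4-en-3-yl pyridine-2-carboxylate
Product: 19 tert-butyl{[(2S,4R,5E)-4-ethyl-2-methyloct-5-en-1-yl]oxy}dimethylsilane, via Grignard reagent 18 (not isolated)
Conditions: 17, Mg, THF, 40 °C; CuBr·SMe2 (0.5 equiv, not consumed), THF, −40 °C; then 15, −40 → 0 °C; aq. NH4Cl
Reagents that add atoms: none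
Why: Copper-mediated anti SN2′ allylic substitution of a picolinate by a Grignard reagent: chelation by the picolinoxy group directs the alkylcopper to the γ carbon anti to the leaving group, so the S carbinol chirality is transferred to C10 (R) and the new C11=C12 alkene forms E from the conformer with the carbinol hydrogen in the alkene plane.

Step 11
Reactants: 19 tert-butyl{[(2S,4R,5E)-4-ethyl-2-methyloct-5-en-1-yl]oxy}dimethylsilane
Product: 20 (2S,4R,5E)-1-bromo-4-ethyl-2-methyloct-5-ene
Conditions: Ph3PBr2, CH2Cl2, 0 → 25 °C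
Reagents that add atoms: dibromotriphenylphosphorane, BrP(Br)(c1ccccc1)(c1ccccc1)c1ccccc1
Why: Direct bromination of a primary silyl ether: O-phosphonium activation and SN2 attack of bromide at the primary carbon, remote from both stereocentres.

Step 12
Reactants: 20 (2S,4R,5E)-1-bromo-4-ethyl-2-methyloct-5-ene; 11 (3R,4S,5E)-1-[(tert-butyldimethylsilyl)oxy]-4-ethyl-6-iodooct-5-en-3-ol
Product: 22 (3R,4S,5E,8S,10R,11E)-1-[(tert-butyldimethylsilyl)oxy]-4,6,10-triethyl-8-methyltetradeca-5,11-dien-3-ol, via alkylzinc bromide 21 (not isolated)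
Conditions: 20, Zn dust, LiCl, THF, 50 °C; then 11, Pd(OAc)2 (2 mol %), SPhos (4 mol %), THF, 25 °C
Reagents that add atoms: none
Why: Negishi sp3–sp2 cross-coupling: zinc insertion into the primary bromide gives an alkylzinc that tolerates the free hydroxyl group, and coupling at the alkenyl iodide proceeds with retention, so the C7 chain ends trans to C4 (5E).

Step 13
Reactants: 22 (3R,4S,5E,8S,10R,11E)-1-[(tert-butyldimethylsilyl)oxy]-4,6,10-triethyl-8-methyltetradeca-5,11-dien-3-ol
Product: 23 (3R,4S,5E,8S,10R,11E)-1-[(tert-butyldimethylsilyl)oxy]-4,6,10-triethyl-8-methyltetradeca-5,11-dien-3-yl methanesulfonate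
Conditions: MsCl, Et3N, CH2Cl2, −10 °C
Reagents that add atoms: methanesulfonyl chloride, CS(=O)(=O)Cl
Why: Mesylation turns the C3 hydroxyl into a leaving group without changing its configuration.

Step 14
Reactants: 23 (3R,4S,5E,8S,10R,11E)-1-[(tert-butyldimethylsilyl)oxy]-4,6,10-triethyl-8-methyltetradeca-5,11-dien-3-yl methanesulfonate
Product: 24 tert-butyl{[(3S,4S,5E,8S,10R,11E)-4,6,10-triethyl-3-hydroperoxy-8-methyltetradeca-5,11-dien-1-yl]oxy}dimethylsilane
Conditions: 50 % aq. H2O2 (large excess), KOH, MeOH–THF, 0 → 25 °C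
Reagents that add atoms: hydrogen peroxide, OO
Why: SN2 displacement of the secondary mesylate by hydroperoxide anion, a strong alpha-effect nucleophile of low basicity, which inverts C3 from R to S.

Step 15
Reactants: 24 tert-butyl{[(3S,4S,5E,8S,10R,11E)-4,6,10-triethyl-3-hydroperoxy-8-methyltetradeca-5,11-dien-1-yl]oxy}dimethylsilane
Product: 26 tert-butyl(2-{(3S,4S,6R)-4,6-diethyl-6-[(2S,4R,5E)-4-ethyl-2-methyloct-5-en-1-yl]-1,2-dioxan-3-yl}ethoxy)dimethylsilane, via organomercurial 25 (not isolated)
Conditions: Hg(OAc)2 (1.1 equiv), CH2Cl2, 0 → 25 °C, dark; then NaBH4, 2 M aq. NaOH, 0 °C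
Reagents that add atoms: none
Why: Divalent mercury adds to the electron-rich trisubstituted C5=C6 alkene to give a mercurinium ion that the terminal oxygen of the C3 hydroperoxide opens at the tertiary carbon C6 anti to mercury, and NaBH4 then replaces the C5–Hg bond by C–H through a ring-carbon radical that cannot reach the collinear geometry needed to attack the O–O bond. The closest known reaction type is the cycloperoxymercuration–hydridodemercuration of unsaturated hydroperoxides to 1,2-dioxanes. The 1,2-dioxane closes in the 6-endo-trig mode, preferred over 5-exo attack at C5 because positive charge is stabilised at the tertiary C6 (Markovnikov control). C6 is set by the E alkene geometry and the C4 stereocentre: anti addition in a chair that keeps the C4 ethyl equatorial (C4–H near the alkene plane, minimal allylic 1,3-strain) forces the C6 ethyl, which is cis to C4 on the alkene, axial and the C7 chain equatorial, which is the 6R configuration, whereas the alternative chair suffers a syn-diaxial ethyl/ethyl contact. The step needs chemoselectivity over the C11=C12 alkene, which is secured by the intramolecular nucleophile, the higher nucleophilicity of the trisubstituted alkene and the use of only a slight excess of Hg(OAc)2; keeping C1 as a silyl ether avoids an acidifying carbonyl group beta to the peroxide during the basic reduction.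

Step 16
Reactants: 26 tert-butyl(2-{(3S,4S,6R)-4,6-diethyl-6-[(2S,4R,5E)-4-ethyl-2-methyloct-5-en-1-yl]-1,2-dioxan-3-yl}ethoxy)dimethylsilane
Product: 27 2-{(3S,4S,6R)-4,6-diethyl-6-[(2S,4R,5E)-4-ethyl-2-methyloct-5-en-1-yl]-1,2-dioxan-3-yl}ethan-1-ol
Conditions: HF·pyridine, pyridine, THF, 0 → 25 °C
Reagents that add atoms: none
Why: Fluoride-mediated desilylation of the primary silyl ether under buffered conditions that should leave the dialkyl peroxide and the alkene untouched.

Step 17
Reactants: 27 2-{(3S,4S,6R)-4,6-diethyl-6-[(2S,4R,5E)-4-ethyl-2-methyloct-5-en-1-yl]-1,2-dioxan-3-yl}ethan-1-ol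
Product: 28 2-{(3S,4S,6R)-4,6-diethyl-6-[(2S,4R,5E)-4-ethyl-2-methyloct-5-en-1-yl]-1,2-dioxan-3-yl}acetic acid
Conditions: TEMPO (20 mol %), PhI(OAc)2 (2.5 equiv), MeCN–H2O (1:1), 25 °C
Reagents that add atoms: water, O
Why: Oxoammonium (TEMPO) oxidation with PhI(OAc)2 as terminal oxidant takes the primary alcohol through the aldehyde hydrate to the acid without affecting the peroxide, the alkene or the stereocentres.

**Compound list**

1 | but-1-yne | CCC#C | starting material
2 | N-methoxy-N-methylpropanamide | CCC(=O)N(C)OC | starting material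
3 | lithium but-1-ynide | [Li]C#CCC | intermediate
4 | hept-4-yn-3-one | CCC#CC(=O)CC | intermediate
5 | (3R)-hept-4-yn-3-ol | CC[C@@H](O)C#CCC | intermediate
6 | (3R)-hept-4-yn-3-yl methanesulfonate | CC[C@@H](OS(C)(=O)=O)C#CCC | intermediate
7 | 3-[(tert-butyldimethylsilyl)oxy]propanal | O=CCCO[Si](C)(C)C(C)(C)C | starting material
8 | (aS)-ethyl(hepta-3,4-dien-3-yl)zinc | CCC([Zn]CC)=[C@]=C([H])CC | intermediate
9 | (3R,4S)-1-[(tert-butyldimethylsilyl)oxy]-4-ethyloct-5-yn-3-ol | CCC#C[C@H](CC)[C@H](O)CCO[Si](C)(C)C(C)(C)C | intermediate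
10 | (5E)-alkenylzirconocene chloride from 9, with Cp2ZrCl on C6 and a second Cp2ZrCl on the C3 oxygen | CC/C(=C\[C@H](CC)[C@@H](CCO[Si](C)(C)C(C)(C)C)O[Zr](Cl)(C1C=CC=C1)C1C=CC=C1)[Zr](Cl)(C1C=CC=C1)C1C=CC=C1 | intermediate
11 | (3R,4S,5E)-1-[(tert-butyldimethylsilyl)oxy]-4-ethyl-6-iodooct-5-en-3-ol | CC/C(I)=C\[C@H](CC)[C@H](O)CCO[Si](C)(C)C(C)(C)C | intermediate
12 | (3S)-hept-4-yn-3-ol | CC[C@H](O)C#CCC | intermediate
13 | (3S,4E)-hept-4-en-3-ol | CC[C@H](O)/C=C/CC | intermediate
14 | pyridine-2-carboxylic acid | OC(=O)c1ccccn1 | starting material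
15 | (3S,4E)-hept-4-en-3-yl pyridine-2-carboxylate | CC[C@H](OC(=O)c1ccccn1)/C=C/CC | intermediate
16 | (2R)-3-bromo-2-methylpropan-1-ol | BrC[C@H](C)CO | starting material
17 | [(2R)-3-bromo-2-methylpropoxy](tert-butyl)dimethylsilane | BrC[C@H](C)CO[Si](C)(C)C(C)(C)C | intermediate
18 | {(2R)-3-[(tert-butyldimethylsilyl)oxy]-2-methylpropyl}magnesium bromide | Br[Mg]C[C@H](C)CO[Si](C)(C)C(C)(C)C | intermediate
19 | tert-butyl{[(2S,4R,5E)-4-ethyl-2-methyloct-5-en-1-yl]oxy}dimethylsilane | CC/C=C/[C@H](CC)C[C@H](C)CO[Si](C)(C)C(C)(C)C | intermediate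
20 | (2S,4R,5E)-1-bromo-4-ethyl-2-methyloct-5-ene | CC/C=C/[C@H](CC)C[C@H](C)CBr | intermediate
21 | [(2S,4R,5E)-4-ethyl-2-methyloct-5-en-1-yl]zinc bromide | CC/C=C/[C@H](CC)C[C@H](C)C[Zn]Br | intermediate
22 | (3R,4S,5E,8S,10R,11E)-1-[(tert-butyldimethylsilyl)oxy]-4,6,10-triethyl-8-methyltetradeca-5,11-dien-3-ol | CC/C=C/[C@H](CC)C[C@H](C)C/C(CC)=C/[C@H](CC)[C@H](O)CCO[Si](C)(C)C(C)(C)C | intermediate
23 | (3R,4S,5E,8S,10R,11E)-1-[(tert-butyldimethylsilyl)oxy]-4,6,10-triethyl-8-methyltetradeca-5,11-dien-3-yl methanesulfonate | CC/C=C/[C@H](CC)C[C@H](C)C/C(CC)=C/[C@H](CC)[C@H](OS(C)(=O)=O)CCO[Si](C)(C)C(C)(C)C | intermediate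
24 | tert-butyl{[(3S,4S,5E,8S,10R,11E)-4,6,10-triethyl-3-hydroperoxy-8-methyltetradeca-5,11-dien-1-yl]oxy}dimethylsilane | CC/C=C/[C@H](CC)C[C@H](C)C/C(CC)=C/[C@H](CC)[C@@H](OO)CCO[Si](C)(C)C(C)(C)C | intermediate
25 | tert-butyl(2-{(3S,4R,5S,6R)-5-(acetoxymercurio)-4,6-diethyl-6-[(2S,4R,5E)-4-ethyl-2-methyloct-5-en-1-yl]-1,2-dioxan-3-yl}ethoxy)dimethylsilane (Hg equatorial, trans to O1) | CC/C=C/[C@H](CC)C[C@H](C)C[C@]1(CC)[C@@H]([Hg]OC(C)=O)[C@H](CC)[C@H](CCO[Si](C)(C)C(C)(C)C)OO1 | intermediate
26 | tert-butyl(2-{(3S,4S,6R)-4,6-diethyl-6-[(2S,4R,5E)-4-ethyl-2-methyloct-5-en-1-yl]-1,2-dioxan-3-yl}ethoxy)dimethylsilane | CC/C=C/[C@H](CC)C[C@H](C)C[C@]1(CC)C[C@H](CC)[C@H](CCO[Si](C)(C)C(C)(C)C)OO1 | intermediate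
27 | 2-{(3S,4S,6R)-4,6-diethyl-6-[(2S,4R,5E)-4-ethyl-2-methyloct-5-en-1-yl]-1,2-dioxan-3-yl}ethan-1-ol | CC/C=C/[C@H](CC)C[C@H](C)C[C@]1(CC)C[C@H](CC)[C@H](CCO)OO1 | intermediate
28 | 2-{(3S,4S,6R)-4,6-diethyl-6-[(2S,4R,5E)-4-ethyl-2-methyloct-5-en-1-yl]-1,2-dioxan-3-yl}acetic acid | CC/C=C/[C@H](CC)C[C@H](C)C[C@]1(CC)C[C@H](CC)[C@H](CC(=O)O)OO1 | target

**Totals.** Total step count: 17. Longest linear sequence: 12 steps (steps 1, 6, 7, 8, 10, 11, 12, 13, 14, 15, 16, 17).

**Steps most likely to fail**

1. Step 14. Substitution at the hindered, beta-branched secondary carbon C3 may lose to base-induced elimination toward the allylic C4–H (giving a conjugated diene) or to participation of the homoallylic alkene, and inversion may be incomplete. The fallback sets out from 23 and comes back at 24, and replaces free hydrogen peroxide by a masked, more nucleophilic and less basic peroxide carrier. Ozonolysis of 2,3-dimethylbut-2-ene in methanol would give 2-methoxypropan-2-yl hydroperoxide F1. Its caesium salt (CsOH·H2O, DMF, 0 °C) should displace the mesylate of 23 with inversion to give the peroxyketal tert-butyl{[(3S,4S,5E,8S,10R,11E)-4,6,10-triethyl-3-[(2-methoxypropan-2-yl)peroxy]-8-methyltetradeca-5,11-dien-1-yl]oxy}dimethylsilane F2. Mild hydrolysis (AcOH–H2O–THF, 25 °C) would then release hydroperoxide 24.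

2. Step 15. Ring closure may lose regiocontrol (5-exo attack at C5), mercury may add to the C11=C12 alkene, or the borohydride step may reverse the mercuration (deoxymercuration back to alkene and hydroperoxide). The fallback sets out from 24 and comes back at 26, and replaces the reversible mercury electrophile and hydride demercuration by an irreversible iodonium closure and a radical chain reduction. N-Iodosuccinimide (CH2Cl2, 0 °C, dark) should give by the same anti 6-endo cyclisation tert-butyl(2-{(3S,4R,5S,6R)-4,6-diethyl-6-[(2S,4R,5E)-4-ethyl-2-methyloct-5-en-1-yl]-5-iodo-1,2-dioxan-3-yl}ethoxy)dimethylsilane F3. Its C5–I bond would be reduced with Bu3SnH and Et3B/air in toluene at 0 °C to give 26.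

3. Step 10. Both termini of the allyl unit carry an ethyl group, so direct alpha-substitution instead of gamma-attack gives the C10 epimer, and incomplete chirality transfer has the same effect. The fallback sets out from 5 (and Grignard reagent 18, made as in step 10) and comes back at 19, and switches to a phosphine-directed syn SN2′ delivery from the enantiomeric alcohol. Trans-reduction of 5 with NaAlH2(OCH2CH2OMe)2 would give (3R,4E)-hept-4-en-3-ol F4. Esterification with 2-(diphenylphosphanyl)benzoic acid (DCC, DMAP) would give (3R,4E)-hept-4-en-3-yl 2-(diphenylphosphanyl)benzoate F5. The phosphine binds copper (CuBr·SMe2, Et2O, 25 °C) and should deliver the alkyl group of 18 to the gamma carbon on the face of the leaving group, which from the R ester again gives the 10R centre and the E alkene of 19.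

**Further compounds**

F1 | step 14 | 2-methoxypropan-2-yl hydroperoxide | COC(C)(C)OO
F2 | step 14 | tert-butyl{[(3S,4S,5E,8S,10R,11E)-4,6,10-triethyl-3-[(2-methoxypropan-2-yl)peroxy]-8-methyltetradeca-5,11-dien-1-yl]oxy}dimethylsilane | CC/C=C/[C@H](CC)C[C@H](C)C/C(CC)=C/[C@H](CC)[C@@H](OOC(C)(C)OC)CCO[Si](C)(C)C(C)(C)C
F3 | step 15 | tert-butyl(2-{(3S,4R,5S,6R)-4,6-diethyl-6-[(2S,4R,5E)-4-ethyl-2-methyloct-5-en-1-yl]-5-iodo-1,2-dioxan-3-yl}ethoxy)dimethylsilane | CC/C=C/[C@H](CC)C[C@H](C)C[C@]1(CC)[C@@H](I)[C@H](CC)[C@H](CCO[Si](C)(C)C(C)(C)C)OO1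
F4 | step 10 | (3R,4E)-hept-4-en-3-ol | CC[C@@H](O)/C=C/CC
F5 | step 10 | (3R,4E)-hept-4-en-3-yl 2-(diphenylphosphanyl)benzoate | CC[C@@H](OC(=O)c1ccccc1P(c1ccccc1)c1ccccc1)/C=C/CC
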